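## Retrosynthetic overview

1. Target ⇒ palmitoyl chloride plus an (S)-configured primary alcohol that carries N-TIPS and O-TES groups (ester C–O bond; both silyl groups come off last).
2. The CH2OH group and the only stereocentre ⇒ enantioselective CuH-catalysed hydroboration (the new step), then C–B oxidation, of a 1,1-disubstituted alkene on indole C3.
3. That alkene ⇒ Negishi coupling (indole C3–C(sp2) bond) of a 3-indolylzinc with the vinyl triflate of silylated 3-hydroxy-3-methylbutan-2-one.
4. The prenyl group ⇒ arylcopper substitution on prenyl bromide at C5 of N-TIPS-5-bromoindole.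
5. No ring is formed: the indole bicycle is bought intact as 5-bromoindole.

The ligand enantiomer in step 7 is the one that gives the (R)-boronate; the sense is checked in the first run.

## Route

Step 1
Reactants: 1 5-bromo-1H-indole
Product: 3 5-bromo-1-(triisopropylsilyl)-1H-indole, via sodium 5-bromoindol-1-ide 2 (not isolated)
Conditions: NaH, THF, 0 °C; then TIPSCl, 0 °C to rt
Reagents that add atoms: triisopropylsilyl chloride, CC(C)[Si](Cl)(C(C)C)C(C)C
Why: N-silylation of the sodium indolide (substitution at silicon) gives a group that masks N–H, screens C2 against lithiation and bromination, and survives organolithium reagents.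

Step 2
Reactants: 3 5-bromo-1-(triisopropylsilyl)-1H-indole; 4 1-bromo-3-methylbut-2-ene (prenyl bromide)
Product: 7 5-(3-methylbut-2-en-1-yl)-1-(triisopropylsilyl)-1H-indole, via 5-indolyllithium 5 (not isolated), via 5-indolylcopper 6 (not isolated)
Conditions: t-BuLi (2 equiv), THF, −78 °C; CuBr·SMe2, −78 to −40 °C; then 4, −40 to 0 °C
Reagents that add atoms: none
Why: Bromine–lithium exchange, transmetalation to copper and SN2 allylic substitution, in which the arylcopper attacks the unhindered CH2 end of prenyl bromide because attack at the other end would build a quaternary carbon.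

Step 3
Reactants: 7 5-(3-methylbut-2-en-1-yl)-1-(triisopropylsilyl)-1H-indole
Product: 8 3-bromo-5-(3-methylbut-2-en-1-yl)-1-(triisopropylsilyl)-1H-indole
Conditions: NBS (1.0 equiv), THF, −78 °C, dark
Reagents that add atoms: N-bromosuccinimide, O=C1CCC(=O)N1Br
Why: Electrophilic aromatic bromination at C3, the most nucleophilic indole carbon (C2 is screened by the silyl group), which at −78 °C is far faster than bromonium formation at the trisubstituted alkene.

Step 4
Reactants: 9 3-hydroxy-3-methylbutan-2-one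
Product: 10 3-methyl-3-(triethylsilyloxy)butan-2-one
Conditions: TESOTf, 2,6-lutidine, CH2Cl2, −78 to 0 °C
Reagents that add atoms: triethylsilyl trifluoromethanesulfonate, CC[Si](CC)(CC)OS(=O)(=O)C(F)(F)F
Why: O-silylation of a tertiary alcohol with a silyl triflate and a hindered base is fast at low temperature and leaves the ketone untouched.

Step 5
Reactants: 10 3-methyl-3-(triethylsilyloxy)butan-2-one
Product: 12 3-methyl-3-(triethylsilyloxy)but-1-en-2-yl trifluoromethanesulfonate, via potassium enolate 11 (not isolated)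
Conditions: KN(SiMe3)2, THF, −78 °C; then PhNTf2, −78 to 0 °C
Reagents that add atoms: N-phenylbis(trifluoromethanesulfonimide), O=S(=O)(N(c1ccccc1)S(=O)(=O)C(F)(F)F)C(F)(F)F
Why: Enolate O-sulfonylation (vinyl triflate formation) can give only the terminal enol triflate because the methyl group is the only carbon with α-hydrogens.

Step 6
Reactants: 8 3-bromo-5-(3-methylbut-2-en-1-yl)-1-(triisopropylsilyl)-1H-indole; 12 3-methyl-3-(triethylsilyloxy)but-1-en-2-yl trifluoromethanesulfonate
Product: 15 3-[3-methyl-3-(triethylsilyloxy)but-1-en-2-yl]-5-(3-methylbut-2-en-1-yl)-1-(triisopropylsilyl)-1H-indole, via 3-indolyllithium 13 (not isolated), via 3-indolylzinc chloride 14 (not isolated)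
Conditions: t-BuLi (2 equiv), THF, −78 °C; ZnCl2, −78 °C to rt; then 12, Pd2(dba)3 (2.5 mol%), SPhos (10 mol%), 50 °C
Reagents that add atoms: none
Why: Negishi cross-coupling, in which bromine–lithium exchange at C3 and transmetalation to zinc are followed by oxidative addition of zerovalent palladium into the vinyl triflate, transmetalation and reductive elimination to forge the indole C3–C(sp2) bond, with the silyl groups and the prenyl alkene inert.

Step 7
Reactants: 15 3-[3-methyl-3-(triethylsilyloxy)but-1-en-2-yl]-5-(3-methylbut-2-en-1-yl)-1-(triisopropylsilyl)-1H-indole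
Product: 16 3-[(2R)-3-methyl-1-(4,4,5,5-tetramethyl-1,3,2-dioxaborolan-2-yl)-3-(triethylsilyloxy)butan-2-yl]-5-(3-methylbut-2-en-1-yl)-1-(triisopropylsilyl)-1H-indole
Conditions: CuCl (5 mol%), DTBM-SEGPHOS (6 mol%, its enantiomer chosen for the (2R) boronate), NaOtBu (10 mol%), HBpin (2 equiv), toluene, 40 °C
Reagents that add atoms: pinacolborane, [H]B1OC(C)(C)C(C)(C)O1
Why: Proposed new method: CuH-catalysed enantioselective anti-Markovnikov hydroboration of a 1,1-disubstituted alkene whose two substituents are a 3-indolyl ring and a fully substituted silyloxy-bearing carbon, a substrate class on which it has not been shown; the ligand-bound CuH formed from CuCl, NaOtBu and HBpin adds syn across C=CH2 with copper on the terminal carbon and hydride on the internal carbon, the C2-symmetric bisphosphine pocket distinguishes the flat indolyl group from the bulky CMe2OSiEt3 group so that hydride reaches one face only and fixes the stereocentre, and σ-bond metathesis of the primary alkylcopper with HBpin then releases the boronate and regenerates CuH; the alkylcopper has no β-leaving group, the unactivated trisubstituted prenyl alkene does not insert, and the closest known reaction type is the CuH–bisphosphine hydroboration and hydroamination of α-alkylstyrenes.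

Step 8
Reactants: 16 3-[(2R)-3-methyl-1-(4,4,5,5-tetramethyl-1,3,2-dioxaborolan-2-yl)-3-(triethylsilyloxy)butan-2-yl]-5-(3-methylbut-2-en-1-yl)-1-(triisopropylsilyl)-1H-indole
Product: 17 (2S)-3-methyl-2-[5-(3-methylbut-2-en-1-yl)-1-(triisopropylsilyl)-1H-indol-3-yl]-3-(triethylsilyloxy)butan-1-ol
Conditions: NaBO3·4H2O, THF/H2O (1:1), rt
Reagents that add atoms: sodium perborate tetrahydrate, [Na+].[O-]OB=O.O.O.O.O
Why: Boronate oxidation by 1,2-migration from boron to oxygen converts C–B into C–OH without touching the stereocentre (it is β to boron), and mild perborate spares both silyl groups and the prenyl alkene.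

Step 9
Reactants: 17 (2S)-3-methyl-2-[5-(3-methylbut-2-en-1-yl)-1-(triisopropylsilyl)-1H-indol-3-yl]-3-(triethylsilyloxy)butan-1-ol; 18 hexadecanoyl chloride (palmitoyl chloride)
Product: 19 (2S)-3-methyl-2-[5-(3-methylbut-2-en-1-yl)-1-(triisopropylsilyl)-1H-indol-3-yl]-3-(triethylsilyloxy)butyl hexadecanoate
Conditions: pyridine, DMAP (cat.), CH2Cl2, 0 °C to rt
Reagents that add atoms: none
Why: DMAP-catalysed nucleophilic acyl substitution (esterification) at the only free hydroxyl, since the tertiary oxygen and the indole nitrogen are both silylated.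

Step 10
Reactants: 19 (2S)-3-methyl-2-[5-(3-methylbut-2-en-1-yl)-1-(triisopropylsilyl)-1H-indol-3-yl]-3-(triethylsilyloxy)butyl hexadecanoate
Product: 20 (2S)-3-hydroxy-3-methyl-2-[5-(3-methylbut-2-en-1-yl)-1H-indol-3-yl]butyl hexadecanoate (CNP0125367.1)
Conditions: Bu4NF, AcOH (1:1, 3 equiv), THF, 0 °C to rt
Reagents that add atoms: none
Why: Fluoride-induced desilylation cleaves the N–Si and O–Si bonds, acetic acid buffering prevents ester cleavage or acyl migration, and no bond to the stereocentre is broken.

## Compound list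

1 | 5-bromo-1H-indole | Brc1ccc2[nH]ccc2c1 | starting material
2 | sodium 5-bromoindol-1-ide | [Na+].Brc1ccc2[n-]ccc2c1 | intermediate
3 | 5-bromo-1-(triisopropylsilyl)-1H-indole | CC(C)[Si](C(C)C)(C(C)C)n1ccc2cc(Br)ccc21 | intermediate
4 | 1-bromo-3-methylbut-2-ene (prenyl bromide) | CC(C)=CCBr | starting material
5 | [1-(triisopropylsilyl)-1H-indol-5-yl]lithium | [Li]c1ccc2c(c1)ccn2[Si](C(C)C)(C(C)C)C(C)C | intermediate
6 | [1-(triisopropylsilyl)-1H-indol-5-yl]copper | [Cu]c1ccc2c(c1)ccn2[Si](C(C)C)(C(C)C)C(C)C | intermediate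
7 | 5-(3-methylbut-2-en-1-yl)-1-(triisopropylsilyl)-1H-indole | CC(C)=CCc1ccc2c(c1)ccn2[Si](C(C)C)(C(C)C)C(C)C | intermediate
8 | 3-bromo-5-(3-methylbut-2-en-1-yl)-1-(triisopropylsilyl)-1H-indole | CC(C)=CCc1ccc2c(c1)c(Br)cn2[Si](C(C)C)(C(C)C)C(C)C | intermediate
9 | 3-hydroxy-3-methylbutan-2-one | CC(=O)C(C)(C)O | starting material
10 | 3-methyl-3-(triethylsilyloxy)butan-2-one | CC(=O)C(C)(C)O[Si](CC)(CC)CC | intermediate
11 | potassium 3-methyl-3-(triethylsilyloxy)but-1-en-2-olate | [K+].[O-]C(=C)C(C)(C)O[Si](CC)(CC)CC | intermediate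
12 | 3-methyl-3-(triethylsilyloxy)but-1-en-2-yl trifluoromethanesulfonate | C=C(OS(=O)(=O)C(F)(F)F)C(C)(C)O[Si](CC)(CC)CC | intermediate
13 | [5-(3-methylbut-2-en-1-yl)-1-(triisopropylsilyl)-1H-indol-3-yl]lithium | CC(C)=CCc1ccc2c(c1)c([Li])cn2[Si](C(C)C)(C(C)C)C(C)C | intermediate
14 | chloro[5-(3-methylbut-2-en-1-yl)-1-(triisopropylsilyl)-1H-indol-3-yl]zinc | CC(C)=CCc1ccc2c(c1)c([Zn]Cl)cn2[Si](C(C)C)(C(C)C)C(C)C | intermediate
15 | 3-[3-methyl-3-(triethylsilyloxy)but-1-en-2-yl]-5-(3-methylbut-2-en-1-yl)-1-(triisopropylsilyl)-1H-indole | C=C(c1cn([Si](C(C)C)(C(C)C)C(C)C)c2ccc(CC=C(C)C)cc12)C(C)(C)O[Si](CC)(CC)CC | intermediate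
16 | 3-[(2R)-3-methyl-1-(4,4,5,5-tetramethyl-1,3,2-dioxaborolan-2-yl)-3-(triethylsilyloxy)butan-2-yl]-5-(3-methylbut-2-en-1-yl)-1-(triisopropylsilyl)-1H-indole | CC1(C)OB(C[C@H](c2cn([Si](C(C)C)(C(C)C)C(C)C)c3ccc(CC=C(C)C)cc23)C(C)(C)O[Si](CC)(CC)CC)OC1(C)C | intermediate
17 | (2S)-3-methyl-2-[5-(3-methylbut-2-en-1-yl)-1-(triisopropylsilyl)-1H-indol-3-yl]-3-(triethylsilyloxy)butan-1-ol | OC[C@H](c1cn([Si](C(C)C)(C(C)C)C(C)C)c2ccc(CC=C(C)C)cc12)C(C)(C)O[Si](CC)(CC)CC | intermediate
18 | hexadecanoyl chloride (palmitoyl chloride) | CCCCCCCCCCCCCCCC(=O)Cl | starting material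
19 | (2S)-3-methyl-2-[5-(3-methylbut-2-en-1-yl)-1-(triisopropylsilyl)-1H-indol-3-yl]-3-(triethylsilyloxy)butyl hexadecanoate | CCCCCCCCCCCCCCCC(=O)OC[C@H](c1cn([Si](C(C)C)(C(C)C)C(C)C)c2ccc(CC=C(C)C)cc12)C(C)(C)O[Si](CC)(CC)CC | intermediate
20 | (2S)-3-hydroxy-3-methyl-2-[5-(3-methylbut-2-en-1-yl)-1H-indol-3-yl]butyl hexadecanoate | CCCCCCCCCCCCCCCC(=O)OC[C@H](c1c[nH]c2ccc(CC=C(C)C)cc12)C(C)(C)O | target

## Step count and risks

Total step count: 10. Longest linear sequence: 8 steps (1, 2, 3, 6, 7, 8, 9, 10 from 5-bromoindole); the triflate branch (steps 4 and 5) joins at step 6.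

The three steps most likely to fail:

**Step 2 (prenylation).** The risk is attack at the substituted end of prenyl bromide, which would give the 1,1-dimethylallyl isomer, or homocoupling. The fallback sets out from 3 and replaces the stoichiometric organocopper substitution by a catalyst-controlled Suzuki–Miyaura coupling with commercial 3-methylbut-2-en-1-ylboronic acid pinacol ester (Pd(OAc)2, a bulky biaryl monophosphine chosen for the linear product, K3PO4, THF/H2O, 40 °C). It comes back to the route at 7. It makes no new compound, and its entry F0 stands for none.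

**Step 6 (Negishi coupling).** The risk is slow coupling at the hindered vinyl triflate, with protodemetalation returning 7. The fallback sets out from 8 and 10. The 3-indolyllithium 13, generated from 8 by bromine–lithium exchange as in step 6, is added at −78 °C to ketone 10 in the presence of anhydrous CeCl3, which suppresses enolisation of the methyl ketone. This gives the racemic tertiary carbinol 3-methyl-2-[5-(3-methylbut-2-en-1-yl)-1-(triisopropylsilyl)-1H-indol-3-yl]-3-(triethylsilyloxy)butan-2-ol F1. Dehydration of F1 with Burgess reagent (benzene, 50 °C) can place the double bond only toward the methyl group, because the other neighbour of the carbinol carbon is quaternary. The fallback comes back to the route at 15.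

**Step 7 (the proposed new hydroboration).** The risk is that the hindered alkene, twisted out of conjugation with the indole, inserts slowly or with modest enantioselectivity. The fallback uses known chemistry, sets out from 15 and comes back at 17. Hydroboration of 15 with 9-BBN (THF, 50 °C), which is selective for the 1,1-disubstituted alkene over the trisubstituted prenyl alkene, gives the racemic borane 3-[1-(9-borabicyclo[3.3.1]nonan-9-yl)-3-methyl-3-(triethylsilyloxy)butan-2-yl]-5-(3-methylbut-2-en-1-yl)-1-(triisopropylsilyl)-1H-indole F2. Oxidation of F2 in the same flask with NaBO3·4H2O gives the racemic alcohol 3-methyl-2-[5-(3-methylbut-2-en-1-yl)-1-(triisopropylsilyl)-1H-indol-3-yl]-3-(triethylsilyloxy)butan-1-ol F3. The alcohol F3 is then resolved classically: esterification with (S)-2-methoxy-2-phenylacetic acid (DCC, DMAP, CH2Cl2, 0 °C) gives two diastereomeric esters, which are separated by preparative HPLC on silica. The wanted ester is (2S)-3-methyl-2-[5-(3-methylbut-2-en-1-yl)-1-(triisopropylsilyl)-1H-indol-3-yl]-3-(triethylsilyloxy)butyl (2S)-2-methoxy-2-phenylacetate F4. The other ester is (2R)-3-methyl-2-[5-(3-methylbut-2-en-1-yl)-1-(triisopropylsilyl)-1H-indol-3-yl]-3-(triethylsilyloxy)butyl (2S)-2-methoxy-2-phenylacetate F5. The ester F5 is discarded. The configuration of F4 and F5 is assigned by NMR anisotropy analysis of the pair and confirmed by crystallography of a derivative. Methanolysis of F4 (K2CO3, MeOH, rt) returns alcohol 17, and the route continues with step 9.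

## Further compounds

F0 | step 2 | none | none
F1 | step 6 | 3-methyl-2-[5-(3-methylbut-2-en-1-yl)-1-(triisopropylsilyl)-1H-indol-3-yl]-3-(triethylsilyloxy)butan-2-ol (racemic) | CC(O)(c1cn([Si](C(C)C)(C(C)C)C(C)C)c2ccc(CC=C(C)C)cc12)C(C)(C)O[Si](CC)(CC)CC
F2 | step 7 | 3-[1-(9-borabicyclo[3.3.1]nonan-9-yl)-3-methyl-3-(triethylsilyloxy)butan-2-yl]-5-(3-methylbut-2-en-1-yl)-1-(triisopropylsilyl)-1H-indole (racemic) | CC(C)=CCc1ccc2c(c1)c(C(CB1C3CCCC1CCC3)C(C)(C)O[Si](CC)(CC)CC)cn2[Si](C(C)C)(C(C)C)C(C)C
F3 | step 7 | 3-methyl-2-[5-(3-methylbut-2-en-1-yl)-1-(triisopropylsilyl)-1H-indol-3-yl]-3-(triethylsilyloxy)butan-1-ol (racemic) | OCC(c1cn([Si](C(C)C)(C(C)C)C(C)C)c2ccc(CC=C(C)C)cc12)C(C)(C)O[Si](CC)(CC)CC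
F4 | step 7 | (2S)-3-methyl-2-[5-(3-methylbut-2-en-1-yl)-1-(triisopropylsilyl)-1H-indol-3-yl]-3-(triethylsilyloxy)butyl (2S)-2-methoxy-2-phenylacetate | CO[C@H](C(=O)OC[C@H](c1cn([Si](C(C)C)(C(C)C)C(C)C)c2ccc(CC=C(C)C)cc12)C(C)(C)O[Si](CC)(CC)CC)c1ccccc1
F5 | step 7 | (2R)-3-methyl-2-[5-(3-methylbut-2-en-1-yl)-1-(triisopropylsilyl)-1H-indol-3-yl]-3-(triethylsilyloxy)butyl (2S)-2-methoxy-2-phenylacetate | CO[C@H](C(=O)OC[C@@H](c1cn([Si](C(C)C)(C(C)C)C(C)C)c2ccc(CC=C(C)C)cc12)C(C)(C)O[Si](CC)(CC)CC)c1ccccc1
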